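Isochromene numbering is used throughout (C1, O2, C3, C4, C4a, C5, C6, C7, C8, C8a), also for open-chain precursors; the decanoate is put on the C7 alcohol last.
Enabling feature: the 4H-pyran ring (O2-C1-C8a-C4a-C4-C3) with its exocyclic C4a=C5 bond is the anhydrobase of a 4-methylpyrylium ion. C5-C6(=O) is therefore a C-acylated anhydrobase bond, and C6-C7(O)(CH3) is a lactic acid unit.
Key disconnections: C5-C6 (carbocycle) and O2-C1 (pyran ring). Both are made in one operation from an open-chain ethoxy dienone whose C6, C7 and O7 sit in a pivalaldehyde-derived dioxolanone (a temporary ring that serves as acyl donor, O-protection and carrier of the stereo-information).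
Ring order: the temporary dioxolanone forms in step 1. In step 7 the pyran ring closes first, then the carbocycle C4a-C5-C6-C7-C8-C8a as last ring of the skeleton, with loss of the ethoxy group and the temporary ring in the same flask.
Precursor assembly: C8a-C4a by Suzuki-Miyaura coupling of a bromo enone with a beta-boryl enone. The bromo enone comes from (R)-lactic acid (C7 set by self-regeneration of stereocentres, C7-C8 by enolate acylation); the boryl enone comes from octanoyl chloride and propyne.

Key step: step 7

Remark on the chemistry: the stereocentre of the given SMILES is read as (7R). The C=C geometries of 8, 12 and 13 are written as the methods should deliver them. They are of no consequence, because they are equilibrated or lost in step 7.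

Step 1
Reactants: 1 (R)-lactic acid; 2 pivalaldehyde
Product: 3 (2R,5R)-2-tert-butyl-5-methyl-1,3-dioxolan-4-one
Conditions: TsOH·H2O (cat.), H2SO4 (cat.), pentane, reflux, Dean-Stark; crystallisation from Et2O/pentane at -78 °C
Reagents that add atoms: none
Why: Acid-catalysed acetalisation with azeotropic water removal (first stage of the self-regeneration of stereocentres) leaves C5 as in (R)-lactic acid, while the new acetal centre C2 should form mainly cis under thermodynamic control and the cis isomer is purified by low-temperature crystallisation.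

Step 2
Reactants: 3 (2R,5R)-2-tert-butyl-5-methyl-1,3-dioxolan-4-one; 4 (E)-3-ethoxyacryloyl chloride
Product: 6 (2R,5S)-2-tert-butyl-5-[(E)-3-ethoxyprop-2-enoyl]-5-methyl-1,3-dioxolan-4-one, via lithium enolate 5 (not isolated)
Conditions: LiN(iPr)2 (commercial solution, 1.05 equiv), THF, -78 °C; then 4, -78 → -40 °C; aq. NH4Cl
Reagents that add atoms: none
Why: Claisen-type C-acylation of a lactone lithium enolate by an acid chloride, in which the tert-butyl group on C2 shields one face of the planar enolate so that the acyl group enters trans to it and takes the place of the former hydrogen (retention), which sets the quaternary centre that becomes C7 and gives a product without acidic hydrogen that could quench the enolate.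

Step 3
Reactants: 6 (2R,5S)-2-tert-butyl-5-[(E)-3-ethoxyprop-2-enoyl]-5-methyl-1,3-dioxolan-4-one
Product: 8 (2R,5S)-5-[(Z)-2-bromo-3-ethoxyprop-2-enoyl]-2-tert-butyl-5-methyl-1,3-dioxolan-4-one, via dibromide 7 (not isolated)
Conditions: Br2 (1.0 equiv), CH2Cl2, -78 °C; then Et3N (1.5 equiv), -78 → 0 °C
Reagents that add atoms: bromine, BrBr
Why: Addition of bromine to the enol ether double bond and Et3N-induced dehydrobromination (the usual addition-elimination alpha-halogenation of beta-alkoxy enones) puts the halogen on C8a only, and the two stereocentres, the acetal and the lactone have no enolisable position and are not touched.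

Step 4
Reactants: 9 octanoyl chloride; 10 propyne
Product: 11 undec-2-yn-4-one
Conditions: PdCl2(PPh3)2 (2 mol %), CuI (4 mol %), Et3N (1.2 equiv), propyne solution in THF, 0 °C → rt
Reagents that add atoms: none
Why: Acyl Sonogashira coupling of an acid chloride with a terminal alkyne gives the ynone directly, with no risk of over-addition and no stereocentre involved.

Step 5
Reactants: 11 undec-2-yn-4-one
Product: 12 (Z)-2-(4,4,5,5-tetramethyl-1,3,2-dioxaborolan-2-yl)undec-2-en-4-one
Conditions: B2pin2 (1.1 equiv), CuCl (5 mol %), NaOtBu (10 mol %), Xantphos (5 mol %), MeOH (2 equiv), THF, rt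
Reagents that add atoms: bis(pinacolato)diboron, CC1(C)OB(OC1(C)C)B1OC(C)(C)C(C)(C)O1
Why: Copper-catalysed conjugate borylation (syn borylcupration of the ynone, then protonation by MeOH) places boron on the beta carbon C4a for electronic reasons and should give the (Z)-alkene by syn addition.

Step 6
Reactants: 8 (2R,5S)-5-[(Z)-2-bromo-3-ethoxyprop-2-enoyl]-2-tert-butyl-5-methyl-1,3-dioxolan-4-one; 12 (Z)-2-(4,4,5,5-tetramethyl-1,3,2-dioxaborolan-2-yl)undec-2-en-4-one
Product: 13 (2R,5S)-2-tert-butyl-5-[(2E,3E)-2-(ethoxymethylidene)-3-methyl-5-oxododec-3-enoyl]-5-methyl-1,3-dioxolan-4-one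
Conditions: PdCl2(dppf) (5 mol %), CsF (3 equiv), 1,4-dioxane, 60 °C
Reagents that add atoms: none
Why: Suzuki-Miyaura coupling of an electron-poor alkenyl bromide (fast oxidative addition to zerovalent palladium) with an alkenyl pinacol boronate under anhydrous fluoride activation forms C8a-C4a, spares lactone, acetal and enol ether, should carry both double bonds over with retention, and touches no stereocentre.

Step 7
Reactants: 13 (2R,5S)-2-tert-butyl-5-[(2E,3E)-2-(ethoxymethylidene)-3-methyl-5-oxododec-3-enoyl]-5-methyl-1,3-dioxolan-4-one
Product: 16 (7R)-3-heptyl-7-hydroxy-7-methyl-6H-isochromene-6,8(7H)-dione, via pyrylium triflate 14 (not isolated), via methylenepyran 15 (not isolated)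
Conditions: Me3SiOTf (1.1 equiv), CH2Cl2 (0.02 M), -40 °C → rt; then Mg(OTf)2 (20 mol %), iPr2NEt (1.2 equiv), MeCN, 0 → 40 °C; aq. NaHCO3
Reagents that add atoms: none
Why: Proposed new method: Me3SiOTf silylates the C3 carbonyl oxygen of the push-pull dienone 13 to a 1-ethoxy-5-silyloxypentadienyl cation in which the C4-C4a bond rotates freely, the C3 oxygen then closes onto the oxocarbenium carbon C1 (6-exo-trig, the ionic counterpart of an oxa-6π electrocyclisation) and loss of EtOSiMe3 gives the aromatic pyrylium salt 14, so the pyran ring is finished first. Only in 14 is the C5 methyl group strongly C-H acidic: iPr2NEt turns it into the 4-methylene-4H-pyran 15, whose exocyclic carbon C5 adds to the magnesium-chelated acylal carbonyl C6 (6-exo-trig addition-elimination that regains pyrylium aromaticity in the tetrahedral intermediate), the departing hemiacetal alkoxide sheds pivalaldehyde and frees the C7 oxygen, and loss of the second C5 proton gives neutral 16. The closest known reaction types are the acid closure of 5-alkoxypenta-2,4-dienones to pyrylium salts (with the same E/Z isomerisation as in the cyclodehydration stage of the Bohlmann-Rahtz pyridine synthesis), the C-acylation of pyrylium anhydrobases by acid chlorides and anhydrides, soft-enolisation acylation with magnesium salts and amine bases, and the lateral Dieckmann closure of ortho-toluoyl esters; new is a lactone as acyl donor toward an anhydrobase. No stereocentre is formed: C7 is quaternary and non-enolisable and none of its four bonds is broken, so the configuration set in step 2 should appear unchanged as (R) in 16, while the acetal centre leaves with pivalaldehyde. The step needs pyran closure through C1 and not C8, reaction at C5 and not at the heptyl CH2, and six-ring C-acylation instead of intermolecular condensation: C1 is the only carbon with a leaving group (C8 has none and no enolisable neighbour), deprotonation is reversible and only the C5 anhydrobase has an acyl group within six-ring reach (attack on C8 would give a four-membered ring), and dilution favours the intramolecular path.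

Step 8
Reactants: 16 (7R)-3-heptyl-7-hydroxy-7-methyl-6H-isochromene-6,8(7H)-dione; 17 decanoyl chloride
Product: 18 (7R)-3-heptyl-7-methyl-6,8-dioxo-7,8-dihydro-6H-isochromen-7-yl decanoate
Conditions: Et3N (2 equiv), DMAP (20 mol %), CH2Cl2, 0 °C → rt
Reagents that add atoms: none
Why: DMAP-catalysed O-acylation of the tertiary alcohol by an acid chloride (nucleophilic acyl-transfer catalysis) is the usual way to esterify such 7-hydroxy compounds, uses only tertiary amines that cannot exchange the pyran oxygen, and does not break the C7-O bond, so the (R) configuration is kept.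

Compound list
1 | (R)-lactic acid | C[C@@H](O)C(=O)O | starting material
2 | pivalaldehyde | CC(C)(C)C=O | starting material
3 | (2R,5R)-2-tert-butyl-5-methyl-1,3-dioxolan-4-one | C[C@H]1O[C@@H](C(C)(C)C)OC1=O | intermediate
4 | (E)-3-ethoxyacryloyl chloride | CCO/C=C/C(=O)Cl | starting material
5 | lithium (2R)-2-tert-butyl-5-methyl-1,3-dioxol-4-olate (lithium enolate of 3) | [Li+].CC1=C([O-])O[C@H](C(C)(C)C)O1 | intermediate
6 | (2R,5S)-2-tert-butyl-5-[(E)-3-ethoxyprop-2-enoyl]-5-methyl-1,3-dioxolan-4-one | C[C@@]1(C(=O)/C=C/OCC)O[C@@H](C(C)(C)C)OC1=O | intermediate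
7 | (2R,5S)-2-tert-butyl-5-(2,3-dibromo-3-ethoxypropanoyl)-5-methyl-1,3-dioxolan-4-one (mixture at the two CHBr carbons) | C[C@@]1(C(=O)C(Br)C(Br)OCC)O[C@@H](C(C)(C)C)OC1=O | intermediate
8 | (2R,5S)-5-[(Z)-2-bromo-3-ethoxyprop-2-enoyl]-2-tert-butyl-5-methyl-1,3-dioxolan-4-one | C[C@@]1(C(=O)/C(Br)=C/OCC)O[C@@H](C(C)(C)C)OC1=O | intermediate
9 | octanoyl chloride | CCCCCCCC(=O)Cl | starting material
10 | propyne | CC#C | starting material
11 | undec-2-yn-4-one | CC#CC(=O)CCCCCCC | intermediate
12 | (Z)-2-(4,4,5,5-tetramethyl-1,3,2-dioxaborolan-2-yl)undec-2-en-4-one | C/C(B1OC(C)(C)C(C)(C)O1)=C\C(=O)CCCCCCC | intermediate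
13 | (2R,5S)-2-tert-butyl-5-[(2E,3E)-2-(ethoxymethylidene)-3-methyl-5-oxododec-3-enoyl]-5-methyl-1,3-dioxolan-4-one | C[C@@]1(C(=O)/C(=C/OCC)/C(C)=C/C(=O)CCCCCCC)O[C@@H](C(C)(C)C)OC1=O | intermediate
14 | 5-{[(2R,4S)-2-tert-butyl-4-methyl-5-oxo-1,3-dioxolan-4-yl]carbonyl}-2-heptyl-4-methylpyrylium triflate | CCCCCCCc1cc(C)c(C(=O)[C@]2(C)O[C@@H](C(C)(C)C)OC2=O)c[o+]1.[O-]S(=O)(=O)C(F)(F)F | intermediate
15 | (2R,5S)-2-tert-butyl-5-[(6-heptyl-4-methylidene-4H-pyran-3-yl)carbonyl]-5-methyl-1,3-dioxolan-4-one | C=C1C=C(CCCCCCC)OC=C1C(=O)[C@]2(C)O[C@@H](C(C)(C)C)OC2=O | intermediate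
16 | (7R)-3-heptyl-7-hydroxy-7-methyl-6H-isochromene-6,8(7H)-dione | O[C@]1(C)C(=O)C=C2C=C(CCCCCCC)OC=C2C1=O | intermediate
17 | decanoyl chloride | CCCCCCCCCC(=O)Cl | starting material
18 | (7R)-3-heptyl-7-methyl-6,8-dioxo-7,8-dihydro-6H-isochromen-7-yl decanoate | CCCCCCCCCC(=O)O[C@]1(C)C(=O)C=C2C=C(CCCCCCC)OC=C2C1=O | target

Total step count: 8. Longest linear sequence: 6 steps (1, 2, 3, 6, 7, 8).

Steps most likely to fail

Step 7 (labelled step).
- What may go wrong: the neutral methylenepyran may add too slowly to the hindered lactone carbonyl. It would then be consumed by condensation with a second pyrylium ion or with released pivalaldehyde, or the pyrylium ring, unsubstituted at C1, would open hydrolytically.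

Step 6.
- What may go wrong: transmetalation of the electron-poor alkenyl boronate may be slow, with competing protodeboronation. The product may also cyclise prematurely under the basic fluoride.
- Fallback without metal: the C8a-C4a bond is made by conjugate addition. It sets out from 6 and 11 and comes back at 13.
- 6 is hydrolysed (1 M HCl, THF, 0 °C) to 3-[(2R,4S)-2-tert-butyl-4-methyl-5-oxo-1,3-dioxolan-4-yl]-3-oxopropanal F1.
- Et3N-catalysed Michael addition of this 1,3-dicarbonyl compound to the ynone 11 gives the hydroxymethylene dienone F2.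
- HC(OEt)3 with cat. TsOH turns the enol of F2 into the ethyl enol ether 13.

Step 2.
- What may go wrong: O-acylation of the hindered, fully substituted enolate, its fragmentation before acylation, or addition-elimination at the beta carbon of 4.
- Fallback by aldol addition and oxidation: it sets out from 3 (through enolate 5) and comes back at 6.
- Enolate 5 is treated at -78 °C with (E)-3-ethoxyacrolein, with the same facial control by the tert-butyl group, and quenched cold. This gives (2R,5S)-2-tert-butyl-5-[(E)-3-ethoxy-1-hydroxyprop-2-enyl]-5-methyl-1,3-dioxolan-4-one F3, a mixture at the carbinol carbon.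
- Dess-Martin periodinane buffered with NaHCO3 oxidises F3 to 6.

Further compounds
F1 | step 6 | 3-[(2R,4S)-2-tert-butyl-4-methyl-5-oxo-1,3-dioxolan-4-yl]-3-oxopropanal | C[C@@]1(C(=O)CC=O)O[C@@H](C(C)(C)C)OC1=O
F2 | step 6 | (2R,5S)-2-tert-butyl-5-[2-(hydroxymethylidene)-3-methyl-5-oxododec-3-enoyl]-5-methyl-1,3-dioxolan-4-one (tautomer and alkene mixture) | C[C@@]1(C(=O)C(=CO)C(C)=CC(=O)CCCCCCC)O[C@@H](C(C)(C)C)OC1=O
F3 | step 2 | (2R,5S)-2-tert-butyl-5-[(E)-3-ethoxy-1-hydroxyprop-2-enyl]-5-methyl-1,3-dioxolan-4-one | C[C@@]1(C(O)/C=C/OCC)O[C@@H](C(C)(C)C)OC1=O
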